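**Retrosynthetic overview**
1. Atoms are numbered in target-SMILES order (rings A C6/C7/C9/C10/C11/C12, B C10/C11/O14/C15/C33, C C15/C16/C22/C23/O32/C33, D C16/C17/C18/C19/C21/C22, E C21/C22/C23/C24/C29/C30, F C24/O25/C26/C27/C29). The plan rests on ring D: C16 (carrying C15) and C19 (carrying the C20 methyl) are cis and sit on either side of the C21–C22 bond shared with ring E, the imprint of an E,E-diene on a quinone C=C.
2. Endgame disconnections: C2=C3 (Julia–Kocienski on a C3 aldehyde), C30–C31 (methyl coupling of the C30 triflate), O32–C33 (acid closure of the ring E phenol onto the ring B benzofuran, making ring C), and C17=C18 (diimide).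
3. Ring D: intermolecular [4+2] of dienylbenzofuran 15 (C16–C19) with (R)-sulfinyl furanoquinone 26 (C21=C22), then loss of sulfenic acid; the quinone is latent ring E.
4. 15 from creosol: chloroacetone annulation, Claisen/hydroboration for C3–C5, C15 formylation, crotylphosphonate olefination. 26 from 2-hydroxy-5-methoxybenzaldehyde: bromine at the future C22, Dakin oxidation, chloroacetone annulation, Br/Li exchange with menthyl sulfinate, oxidation to the quinone.
5. Ring order: A/B and E/F enter as preformed benzofurans, ring D is formed in the key step, ring C last.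

Key step: step 17

Remark: descriptors quoted with atom numbers (15R, 16R, 19S, 33R) refer to the target-SMILES numbering; TBS = tert-butyldimethylsilyl.

**Ring A fragment**

Step 1
Reactants: 1 2-methoxy-4-methylphenol (creosol); 2 chloroacetone
Product: 3 1-(2-methoxy-4-methylphenoxy)propan-2-one
Conditions: K2CO3, KI (cat.), acetone, reflux
Reagents that add atoms: none
Why: Williamson O-alkylation of the phenoxide by the α-chloroketone (iodide-assisted) is the standard entry to aryloxyacetones; no stereocentre is formed.

Step 2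
Reactants: 3 1-(2-methoxy-4-methylphenoxy)propan-2-one
Product: 4 7-methoxy-3,5-dimethyl-1-benzofuran
Conditions: polyphosphoric acid, toluene, 90 °C
Reagents that add atoms: none
Why: Acid-mediated cyclodehydration of an aryloxyacetone (intramolecular Friedel–Crafts hydroxyalkylation, then loss of water) gives the 3-methylbenzofuran, and only one position ortho to the ether oxygen is free, so the ring closure is regiodefined.

Step 3
Reactants: 4 7-methoxy-3,5-dimethyl-1-benzofuran
Product: 5 3,5-dimethyl-1-benzofuran-7-ol
Conditions: BBr3, CH2Cl2, −78 → 0 °C; H2O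
Reagents that add atoms: none
Why: BBr3 cleavage of the aryl methyl ether (O–B adduct, bromide attack on methyl) frees the C12 oxygen, a demethylation that benzofurans tolerate in the cold.

Step 4
Reactants: 5 3,5-dimethyl-1-benzofuran-7-ol; 6 allyl bromide
Product: 7 7-(allyloxy)-3,5-dimethyl-1-benzofuran
Conditions: K2CO3, acetone, reflux
Reagents that add atoms: none
Why: Williamson allylation places the three carbons C3–C5 on the C12 oxygen for sigmatropic transfer.

Step 5
Reactants: 7 7-(allyloxy)-3,5-dimethyl-1-benzofuran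
Product: 8 6-allyl-3,5-dimethyl-1-benzofuran-7-ol
Conditions: N,N-diethylaniline, 195 °C
Reagents that add atoms: none
Why: The aromatic Claisen rearrangement ([3,3]-shift, then tautomerisation) delivers the allyl group to C6, the only free ortho position, between the oxygen and the C7 methyl.

Step 6
Reactants: 8 6-allyl-3,5-dimethyl-1-benzofuran-7-ol
Product: 10 6-(3-hydroxypropyl)-3,5-dimethyl-1-benzofuran-7-ol, via organoborane 9 (not isolated)
Conditions: 9-BBN (2.5 equiv), THF, 0 °C → rt; then NaOH aq, H2O2, 0 °C → rt
Reagents that add atoms: hydrogen peroxide, OO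
Why: Anti-Markovnikov hydroboration–oxidation of the terminal alkene gives the primary alcohol, the phenol only consuming one B–H and the aromatic furan C=C being inert to 9-BBN.

Step 7
Reactants: 10 6-(3-hydroxypropyl)-3,5-dimethyl-1-benzofuran-7-ol
Product: 11 7-(tert-butyldimethylsilyloxy)-6-[3-(tert-butyldimethylsilyloxy)propyl]-3,5-dimethyl-1-benzofuran
Conditions: TBSCl (2.5 equiv), imidazole, DMF, rt
Reagents that add atoms: tert-butyldimethylsilyl chloride, CC(C)(C)[Si](C)(C)Cl
Why: Imidazole-promoted silylation protects both hydroxyls at once; the aryl silyl ether is chosen because it survives the later acid closure (an acetal would not), and the alkyl one can be removed separately by mild acid.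

Step 8
Reactants: 11 bis-TBS benzofuran
Product: 13 7-(tert-butyldimethylsilyloxy)-6-[3-(tert-butyldimethylsilyloxy)propyl]-3,5-dimethyl-1-benzofuran-2-carbaldehyde, via aryllithium 12 (not isolated)
Conditions: n-BuLi, THF, −78 → −30 °C; DMF, −78 °C → rt; aq NH4Cl
Reagents that add atoms: N,N-dimethylformamide, CN(C)C=O
Why: The furan α-proton (C15–H) is the most acidic C–H, so lithiation and formylation with DMF install regiospecifically the carbon that becomes C16.

Step 9
Reactants: 13 benzofuran-2-carbaldehyde; 14 diethyl (E)-but-2-en-1-ylphosphonate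
Product: 15 7-(tert-butyldimethylsilyloxy)-6-[3-(tert-butyldimethylsilyloxy)propyl]-3,5-dimethyl-2-[(1E,3E)-penta-1,3-dien-1-yl]-1-benzofuran
Conditions: 14, n-BuLi, THF, −78 °C; then 13, DMPU, −78 °C → rt
Reagents that add atoms: none
Why: Horner–Wadsworth–Emmons olefination with the α-lithiated allylic phosphonate forms C16=C17 with E geometry while the E C18=C19 bond comes intact from the reagent, giving the E,E-diene.

**Quinone fragment**

Step 10
Reactants: 16 2-hydroxy-5-methoxybenzaldehyde
Product: 17 3-bromo-2-hydroxy-5-methoxybenzaldehyde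
Conditions: Br2, NaOAc, AcOH, rt
Reagents that add atoms: bromine, BrBr
Why: Electrophilic aromatic bromination is directed by the phenol to its only free ortho position (para is blocked), which puts the halogen on the carbon destined to be C22.

Step 11
Reactants: 17 3-bromo-2-hydroxy-5-methoxybenzaldehyde
Product: 18 3-bromo-2,5-dimethoxybenzaldehyde
Conditions: MeI, K2CO3, DMF, rt
Reagents that add atoms: iodomethane, CI
Why: Williamson methylation caps the oxygen that will become the C23 quinone oxygen.

Step 12
Reactants: 18 3-bromo-2,5-dimethoxybenzaldehyde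
Product: 20 3-bromo-2,5-dimethoxyphenol, via aryl formate 19 (not isolated)
Conditions: mCPBA, CH2Cl2, 0 °C → rt; then KOH, MeOH/H2O, rt
Reagents that add atoms: 3-chloroperbenzoic acid, O=C(OO)c1cccc(Cl)c1
Why: Baeyer–Villiger (Dakin-type) oxidation of the electron-rich benzaldehyde proceeds with aryl migration, and saponification of the formate gives the phenol that becomes the furan oxygen O25.

Step 13
Reactants: 20 3-bromo-2,5-dimethoxyphenol; 2 chloroacetone
Product: 21 1-(3-bromo-2,5-dimethoxyphenoxy)propan-2-one
Conditions: K2CO3, KI (cat.), acetone, reflux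
Reagents that add atoms: none
Why: Williamson O-alkylation as in step 1.

Step 14
Reactants: 21 1-(3-bromo-2,5-dimethoxyphenoxy)propan-2-one
Product: 22 6-bromo-4,7-dimethoxy-3-methyl-1-benzofuran
Conditions: polyphosphoric acid, toluene, 80 °C
Reagents that add atoms: none
Why: Cyclodehydration as in step 2 onto the single free ortho position, which is activated by the neighbouring methoxy group, leaves bromine at benzofuran C6 (the future C22).

Step 15
Reactants: 22 6-bromo-4,7-dimethoxy-3-methyl-1-benzofuran; 23 (1S,2R,5S)-menthyl (R)-p-toluenesulfinate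
Product: 25 (R)-4,7-dimethoxy-3-methyl-6-(p-tolylsulfinyl)-1-benzofuran, via aryllithium 24 (not isolated)
Conditions: n-BuLi, THF, −78 °C; cannulate into 23, THF, −78 °C
Reagents that add atoms: none
Why: Bromine–lithium exchange at −78 °C fixes the metal at C22 (direct deprotonation would instead take the furan C–H), and Andersen substitution at sulfur with inversion turns the (R)-sulfinate into the (R)-sulfoxide, the reagent setting the sulfur stereocentre.

Step 16
Reactants: 25 (R)-4,7-dimethoxy-3-methyl-6-(p-tolylsulfinyl)-1-benzofuran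
Product: 26 (R)-3-methyl-6-(p-tolylsulfinyl)-1-benzofuran-4,7-dione
Conditions: (NH4)2Ce(NO3)6, MeCN/H2O, 0 °C
Reagents that add atoms: water, O
Why: Oxidative demethylation of the para-dimethoxyarene gives the para-quinone with its oxygens from water, conditions that sulfoxides and the furan ring withstand.

**Key step and endgame**

Step 17
Reactants: 15 E,E-dienylbenzofuran; 26 (R)-sulfinyl furanoquinone
Product: 28 (5S,8R)-8-{7-(tert-butyldimethylsilyloxy)-6-[3-(tert-butyldimethylsilyloxy)propyl]-3,5-dimethyl-1-benzofuran-2-yl}-3,5-dimethyl-5,8-dihydronaphtho[2,3-b]furan-4,9-dione, via sulfinyl cycloadduct 27 (not isolated)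
Conditions: CH2Cl2, −20 °C → rt, dark, Ar; solution used directly
Reagents that add atoms: none
Why: A normal-electron-demand Diels–Alder reaction of the diene C16–C19 with the sulfinyl-activated C21=C22 bond, suprafacial on both partners, is followed in the same flask by syn elimination of p-toluenesulfenic acid from the cis C22–S and C21–H, which returns the quinone; the closest known reaction type is the tandem cycloaddition–sulfoxide elimination of enantiopure 2-(p-tolylsulfinyl)quinones with 1-substituted dienes. Ring D is closed by the [4+2] cycloaddition itself, C16–C22 and C19–C21 being formed together. The cis relation of C16 and C19 follows from the E,E geometry of the diene, and their absolute configuration (16R,19S) from endo approach to the quinone face that carries the sulfur lone pair in the conformer with S–O syn-periplanar to C21=C22, which for the (R)-sulfoxide is the face leading to the required enantiomer. The step needs regioselectivity, which should come from the benzofuranyl donor making C19 the nucleophilic diene terminus while the sulfinyl group and the more electron-poor C23 carbonyl make C21 the electrophilic carbon, so that C19 bonds to C21 and C16 to C22. Only one quinone C=C is available because the other is part of the furan ring, and the dihydroquinone is kept cold and reduced at once so that it cannot tautomerise to the naphthalenediol.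

Step 18
Reactants: 28 dihydronaphthofurandione
Product: 29 (5S,8R)-8-{7-(tert-butyldimethylsilyloxy)-6-[3-(tert-butyldimethylsilyloxy)propyl]-3,5-dimethyl-1-benzofuran-2-yl}-3,5-dimethyl-5,8-dihydronaphtho[2,3-b]furan-4,9-diol
Conditions: Na2S2O4, EtOAc/H2O, rt, Ar
Reagents that add atoms: none
Why: Dithionite reduction of the quinone to the hydroquinone removes the driving force for enolisation toward a fully aromatic naphthalene, so C16 and C19 are kept.

Step 19
Reactants: 29 dihydronaphthofurandiol
Product: 30 (5S,8R)-8-{7-(tert-butyldimethylsilyloxy)-6-[3-(tert-butyldimethylsilyloxy)propyl]-3,5-dimethyl-1-benzofuran-2-yl}-3,5-dimethyl-5,6,7,8-tetrahydronaphtho[2,3-b]furan-4,9-diol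
Conditions: KO2CN=NCO2K, AcOH, MeOH/THF, rt, Ar
Reagents that add atoms: none
Why: Diimide reduction transfers H2 in a concerted syn manner to the cis-disubstituted C17=C18 bond without the double-bond migration that metal catalysts could cause, and leaves the aromatic furans and silyl ethers alone.

Step 20
Reactants: 30 tetrahydronaphthofurandiol
Product: 31 (5S,8R)-8-[7-(tert-butyldimethylsilyloxy)-6-(3-hydroxypropyl)-3,5-dimethyl-1-benzofuran-2-yl]-3,5-dimethyl-5,6,7,8-tetrahydronaphtho[2,3-b]furan-4,9-diol
Conditions: PPTS, MeOH, rt, Ar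
Reagents that add atoms: none
Why: Mild acid methanolysis removes the primary alkyl silyl ether selectively (the aryl silyl ether is far less basic at oxygen), so that no acid-labile alkyl silyl group enters the next step.

Step 21
Reactants: 31 hydroquinone triol
Product: 32 hexacyclic phenol (15R,16R,19S,33R) with ring C closed through O32–C33, C30–OH free, C12–OTBS and the 3-hydroxypropyl chain on C6
Conditions: CF3CO2H (5 equiv), CH2Cl2 (0.01 M), −20 → 0 °C, Ar; NaHCO3 quench
Reagents that add atoms: none
Why: Proposed new method: the acid should protonate the electron-rich 2,3-dialkylbenzofuran at C15 (the usual site of electrophilic attack on benzofurans) to give a tertiary benzylic C33 cation stabilised by O14, which the peri phenol O32 captures in a six-membered closure; the B/C fusion can only be cis, so C15 and C33 are set together, and the proton should enter C15 anti to O32 on the face syn to H16 because the rotamer that closes is the one holding C33 and its methyl between H16 and C22 (least allylic 1,3-strain), which gives 15R,33R; the closest known reactions are the acid-catalysed hydroalkoxylation of α-methylstyrenes by phenols to chromans and the acid cyclisation of tryptamines to pyrroloindolines by protonation and capture of a 2,3-disubstituted indole.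

Step 22
Reactants: 32 hexacyclic phenol
Product: 33 C30 trifluoromethanesulfonate of 32
Conditions: PhNTf2, Et3N, DMAP (cat.), CH2Cl2, rt
Reagents that add atoms: N-phenylbis(trifluoromethanesulfonimide), O=S(=O)(N(c1ccccc1)S(=O)(=O)C(F)(F)F)C(F)(F)F
Why: Triflation of the single remaining phenol with PhNTf2 and an amine base is chemoselective over the primary alcohol and the silyl ether.

Step 23
Reactants: 33 aryl triflate
Product: 34 C30-methyl hexacycle (15R,16R,19S,33R) with the 3-hydroxypropyl chain and C12–OTBS
Conditions: MeZnCl (4 equiv), Pd(OAc)2 (cat.), SPhos, THF, 60 °C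
Reagents that add atoms: methylzinc chloride, C[Zn]Cl
Why: Negishi coupling (oxidative addition of the triflate to zerovalent palladium formed in situ, transmetalation from zinc, reductive elimination) with a bulky biarylphosphine copes with the two ortho substituents, and the free alcohol only consumes one equivalent of the zinc reagent.

Step 24
Reactants: 34 C30-methyl alcohol
Product: 35 3-arylpropanal (C3 aldehyde) of the hexacycle
Conditions: Dess–Martin periodinane, pyridine, CH2Cl2, 0 °C → rt
Reagents that add atoms: none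
Why: Dess–Martin oxidation takes the primary alcohol to the aldehyde under buffered, non-acidic conditions that spare the benzylic ether, the furan and the silyl ether.

Step 25
Reactants: 35 aldehyde; 36 5-(ethylsulfonyl)-1-phenyl-1H-tetrazole
Product: 37 O-TBS ether of the target with the (E)-pent-3-enyl chain
Conditions: 36, KN(SiMe3)2, DME, −60 °C; then 35, −60 °C → rt
Reagents that add atoms: none
Why: Julia–Kocienski olefination (addition of the metalated sulfone, Smiles rearrangement, loss of SO2 and tetrazolate) forms C2=C3 with high E selectivity under potassium/DME conditions.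

Step 26
Reactants: 37 O-TBS ether of the target
Product: 38 CNP0281983.1 (15R,16R,19S,33R)
Conditions: Bu4NF, AcOH, THF, 0 °C
Reagents that add atoms: none
Why: Fluoride cleaves the aryl silyl ether, and acetic acid buffering keeps the phenoxide from building up, so the base-sensitive O14–C15 ether is not exposed to elimination.

**Compound list**
1 | 2-methoxy-4-methylphenol (creosol) | COc1cc(C)ccc1O | starting material
2 | chloroacetone | CC(=O)CCl | starting material
3 | 1-(2-methoxy-4-methylphenoxy)propan-2-one | COc1cc(C)ccc1OCC(C)=O | intermediate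
4 | 7-methoxy-3,5-dimethyl-1-benzofuran | COc1cc(C)cc2c(C)coc12 | intermediate
5 | 3,5-dimethyl-1-benzofuran-7-ol | Cc1cc(O)c2occ(C)c2c1 | intermediate
6 | allyl bromide | C=CCBr | starting material
7 | 7-(allyloxy)-3,5-dimethyl-1-benzofuran | C=CCOc1cc(C)cc2c(C)coc12 | intermediate
8 | 6-allyl-3,5-dimethyl-1-benzofuran-7-ol | C=CCc1c(C)cc2c(C)coc2c1O | intermediate
9 | 9-{3-[7-(9-borabicyclo[3.3.1]nonan-9-yloxy)-3,5-dimethyl-1-benzofuran-6-yl]propyl}-9-borabicyclo[3.3.1]nonane (not isolated) | Cc1cc2c(C)coc2c(OB2C3CCCC2CCC3)c1CCCB1C2CCCC1CCC2 | intermediate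
10 | 6-(3-hydroxypropyl)-3,5-dimethyl-1-benzofuran-7-ol | OCCCc1c(C)cc2c(C)coc2c1O | intermediate
11 | 7-(tert-butyldimethylsilyloxy)-6-[3-(tert-butyldimethylsilyloxy)propyl]-3,5-dimethyl-1-benzofuran | CC(C)(C)[Si](C)(C)OCCCc1c(C)cc2c(C)coc2c1O[Si](C)(C)C(C)(C)C | intermediate
12 | 2-lithio derivative of 11 (not isolated) | CC(C)(C)[Si](C)(C)OCCCc1c(C)cc2c(C)c([Li])oc2c1O[Si](C)(C)C(C)(C)C | intermediate
13 | 7-(tert-butyldimethylsilyloxy)-6-[3-(tert-butyldimethylsilyloxy)propyl]-3,5-dimethyl-1-benzofuran-2-carbaldehyde | CC(C)(C)[Si](C)(C)OCCCc1c(C)cc2c(C)c(C=O)oc2c1O[Si](C)(C)C(C)(C)C | intermediate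
14 | diethyl (E)-but-2-en-1-ylphosphonate | C/C=C/CP(=O)(OCC)OCC | starting material
15 | 7-(tert-butyldimethylsilyloxy)-6-[3-(tert-butyldimethylsilyloxy)propyl]-3,5-dimethyl-2-[(1E,3E)-penta-1,3-dien-1-yl]-1-benzofuran | CC(C)(C)[Si](C)(C)OCCCc1c(C)cc2c(C)c(/C=C/C=C/C)oc2c1O[Si](C)(C)C(C)(C)C | intermediate
16 | 2-hydroxy-5-methoxybenzaldehyde | COc1ccc(O)c(C=O)c1 | starting material
17 | 3-bromo-2-hydroxy-5-methoxybenzaldehyde | COc1cc(Br)c(O)c(C=O)c1 | intermediate
18 | 3-bromo-2,5-dimethoxybenzaldehyde | COc1cc(Br)c(OC)c(C=O)c1 | intermediate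
19 | 3-bromo-2,5-dimethoxyphenyl formate (not isolated) | COc1cc(Br)c(OC)c(OC=O)c1 | intermediate
20 | 3-bromo-2,5-dimethoxyphenol | COc1cc(Br)c(OC)c(O)c1 | intermediate
21 | 1-(3-bromo-2,5-dimethoxyphenoxy)propan-2-one | COc1cc(Br)c(OC)c(OCC(C)=O)c1 | intermediate
22 | 6-bromo-4,7-dimethoxy-3-methyl-1-benzofuran | COc1cc(Br)c(OC)c2occ(C)c12 | intermediate
23 | (1S,2R,5S)-2-isopropyl-5-methylcyclohexyl (R)-4-methylbenzenesulfinate | C[C@H]1CC[C@@H]([C@H](C1)O[S@@](=O)c1ccc(C)cc1)C(C)C | starting material
24 | 6-lithio-4,7-dimethoxy-3-methyl-1-benzofuran (not isolated) | COc1cc([Li])c(OC)c2occ(C)c12 | intermediate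
25 | (R)-4,7-dimethoxy-3-methyl-6-(p-tolylsulfinyl)-1-benzofuran | COc1cc([S@](=O)c3ccc(C)cc3)c(OC)c2occ(C)c12 | intermediate
26 | (R)-3-methyl-6-(p-tolylsulfinyl)-1-benzofuran-4,7-dione | Cc1ccc(cc1)[S@@](=O)C1=CC(=O)c2c(C)coc2C1=O | intermediate
27 | cis-fused sulfinyl cycloadduct: (R)-p-tolylsulfinyl on C22, H on C21 syn to it, benzofuranyl on C16 and methyl on C19 cis (not isolated) | CC(C)(C)[Si](C)(C)OCCCc1c(C)cc2c(C)c(oc2c1O[Si](C)(C)C(C)(C)C)[C@@H]3C=C[C@H](C)[C@@H]4C(=O)c5c(C)coc5C(=O)[C@]34[S@](=O)c6ccc(C)cc6 | intermediate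
28 | (5S,8R)-8-{7-(tert-butyldimethylsilyloxy)-6-[3-(tert-butyldimethylsilyloxy)propyl]-3,5-dimethyl-1-benzofuran-2-yl}-3,5-dimethyl-5,8-dihydronaphtho[2,3-b]furan-4,9-dione | CC(C)(C)[Si](C)(C)OCCCc1c(C)cc2c(C)c(oc2c1O[Si](C)(C)C(C)(C)C)[C@@H]3C=C[C@H](C)C4=C3C(=O)c3occ(C)c3C4=O | intermediate
29 | (5S,8R)-5,8-dihydronaphtho[2,3-b]furan-4,9-diol corresponding to 28 | CC(C)(C)[Si](C)(C)OCCCc1c(C)cc2c(C)c(oc2c1O[Si](C)(C)C(C)(C)C)[C@@H]3C=C[C@H](C)c4c3c(O)c3occ(C)c3c4O | intermediate
30 | (5S,8R)-5,6,7,8-tetrahydronaphtho[2,3-b]furan-4,9-diol corresponding to 29 | CC(C)(C)[Si](C)(C)OCCCc1c(C)cc2c(C)c(oc2c1O[Si](C)(C)C(C)(C)C)[C@@H]3CC[C@H](C)c4c3c(O)c3occ(C)c3c4O | intermediate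
31 | (5S,8R)-8-[7-(tert-butyldimethylsilyloxy)-6-(3-hydroxypropyl)-3,5-dimethyl-1-benzofuran-2-yl]-3,5-dimethyl-5,6,7,8-tetrahydronaphtho[2,3-b]furan-4,9-diol | OCCCc1c(C)cc2c(C)c(oc2c1O[Si](C)(C)C(C)(C)C)[C@@H]3CC[C@H](C)c4c3c(O)c3occ(C)c3c4O | intermediate
32 | hexacyclic phenol (15R,16R,19S,33R): ring C closed, C30–OH, C12–OTBS, 3-hydroxypropyl on C6 | OCCCc1c(C)cc2c(c1O[Si](C)(C)C(C)(C)C)O[C@@H]1[C@@H]3CC[C@H](C)c4c3c(c3occ(C)c3c4O)O[C@]21C | intermediate
33 | C30 trifluoromethanesulfonate of 32 | OCCCc1c(C)cc2c(c1O[Si](C)(C)C(C)(C)C)O[C@@H]1[C@@H]3CC[C@H](C)c4c3c(c3occ(C)c3c4OS(=O)(=O)C(F)(F)F)O[C@]21C | intermediate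
34 | C30-methyl hexacycle with 3-hydroxypropyl chain and C12–OTBS | OCCCc1c(C)cc2c(c1O[Si](C)(C)C(C)(C)C)O[C@@H]1[C@@H]3CC[C@H](C)c4c3c(c3occ(C)c3c4C)O[C@]21C | intermediate
35 | C3 aldehyde of 34 | O=CCCc1c(C)cc2c(c1O[Si](C)(C)C(C)(C)C)O[C@@H]1[C@@H]3CC[C@H](C)c4c3c(c3occ(C)c3c4C)O[C@]21C | intermediate
36 | 5-(ethylsulfonyl)-1-phenyl-1H-tetrazole | CCS(=O)(=O)c1nnnn1-c1ccccc1 | starting material
37 | O-TBS ether of the target | C/C=C/CCc1c(C)cc2c(c1O[Si](C)(C)C(C)(C)C)O[C@@H]1[C@@H]3CC[C@H](C)c4c3c(c3occ(C)c3c4C)O[C@]21C | intermediate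
38 | CNP0281983.1 | C/C=C/CCc1c(C)cc2c(c1O)O[C@@H]1[C@@H]3CC[C@H](C)c4c3c(c3occ(C)c3c4C)O[C@]21C | target

**Totals**
Total step count: 26. Longest linear sequence: 19 steps (steps 1–9, then 17–26); the quinone branch (steps 10–16) joins at step 17.

**Steps most likely to fail**

Step 21 (proposed new method). Three processes threaten it: protonation at C33 instead of C15, with capture of the resulting C15 oxocarbenium by O32 to give a five-membered spiroketal (favoured if the closure drifts to thermodynamic control); proton delivery to the other face of C15, giving the C15/C33-epimeric pair; and intermolecular Friedel–Crafts oligomerisation. The fallback uses only known reaction types and sets out from 31. Ag2O in ether would oxidise the hydroquinone to quinone F1. Warming with Et3N in toluene would tautomerise F1 to ortho-quinone methide F2, which closes by oxa-6π electrocyclisation (the chromenol rearrangement of alk-2-enyl quinones) to chromenol F3, in which O32–C33 is formed and C15=C16 is unsaturated. Hydrogenation (H2, [Ir(cod)(PCy3)(py)]PF6, CH2Cl2) can only give the cis B/C fusion, that is H15 and H16 syn to the C34 methyl, and comes back to the route at 32. This detour rebuilds C16 and sets C33 under the influence of the remote C19 only, so separation from the C33-epimeric series would be needed.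

Step 17 (key step). The risks are incomplete facial discrimination by the sulfinyl group (lowering enantiomeric purity, since the auxiliary is lost in the same step), some leakage of regiochemistry, and oxidative aromatisation of ring D before reduction. The fallback replaces auxiliary control by classical resolution at the first robust chiral intermediate. It sets out from 30: (1S)-camphanic chloride, Et3N and DMAP would give bis-camphanate F4, an air-stable pair of diastereomers separable by crystallisation or chromatography. Hydrazine hydrate in THF/MeOH would then cleave the aryl esters and return to the route at 30.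

Step 19. The electron-rich 1,4-dihydro hydroquinone may be oxidised and aromatise (losing C16 and C19) while the reduction is slow at the doubly branched alkene. The fallback changes the sequence to protect, hydrogenate, deprotect, and sets out from 29. Ac2O, pyridine and DMAP would give diacetate F5, which no longer oxidises. Homogeneous hydrogenation (H2, RhCl(PPh3)3, benzene/EtOH) would give tetrahydro diacetate F6. i-Bu2AlH in CH2Cl2 at −78 °C would remove the acetates and return to the route at 30.

**Further compounds**
F1 | step 21 | quinone of 31: (5S,8R)-8-[7-(tert-butyldimethylsilyloxy)-6-(3-hydroxypropyl)-3,5-dimethyl-1-benzofuran-2-yl]-3,5-dimethyl-5,6,7,8-tetrahydronaphtho[2,3-b]furan-4,9-dione | OCCCc1c(C)cc2c(C)c(oc2c1O[Si](C)(C)C(C)(C)C)[C@@H]3CC[C@H](C)C4=C3C(=O)c3occ(C)c3C4=O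
F2 | step 21 | ortho-quinone methide tautomer of F1 (C16=C22, C23=O, C30–OH) | OCCCc1c(C)cc2c(C)c(oc2c1O[Si](C)(C)C(C)(C)C)C3=C4C(=O)c5occ(C)c5C(O)=C4[C@@H](C)CC3
F3 | step 21 | chromenol (19S,33R) with O32–C33 closed and C15=C16 unsaturated | OCCCc1c(C)cc2c(c1O[Si](C)(C)C(C)(C)C)OC1=C3CC[C@H](C)c4c3c(c3occ(C)c3c4O)O[C@]21C
F4 | step 17 | bis[(1S,4R)-camphanate] of 30 | CC(C)(C)[Si](C)(C)OCCCc1c(C)cc2c(C)c(oc2c1O[Si](C)(C)C(C)(C)C)[C@@H]3CC[C@H](C)c4c3c(OC(=O)[C@@]56CC[C@@](C)(C(=O)O5)C6(C)C)c3occ(C)c3c4OC(=O)[C@@]56CC[C@@](C)(C(=O)O5)C6(C)C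
F5 | step 19 | diacetate of 29 | CC(C)(C)[Si](C)(C)OCCCc1c(C)cc2c(C)c(oc2c1O[Si](C)(C)C(C)(C)C)[C@@H]3C=C[C@H](C)c4c3c(OC(C)=O)c3occ(C)c3c4OC(C)=O
F6 | step 19 | diacetate of 30 | CC(C)(C)[Si](C)(C)OCCCc1c(C)cc2c(C)c(oc2c1O[Si](C)(C)C(C)(C)C)[C@@H]3CC[C@H](C)c4c3c(OC(C)=O)c3occ(C)c3c4OC(C)=O
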